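## Structural features

The target, read from its SMILES as the (2R,3R,2′R,3′R) isomer, consists of two 2,3-trans-2,3-diaryl-2,3-dihydrobenzofurans joined only by the C3–C4′ bond. The first unit is benzene ring A (formyl on C5) fused to furan ring G with the 4-hydroxyphenyl ring B on C2; the second is benzene ring C (hydroxyl on C6′) fused to furan ring D with the 4-hydroxyphenyl ring E on C2′ and the 3,5-dihydroxyphenyl ring F on C3′. The four stereocentres form two adjacent pairs, C2/C3 and C2′/C3′, and although C3 sits on C4′, next to C3a′ and so close to C3′, no ring links the pairs, so their mutual configuration cannot be left to substrate control. The real difficulty lies in C3 and C3′, diaryl-substituted benzylic methines without a heteroatom; C2 and C2′ then only have to come out trans to them. Fragile features are the aryl aldehyde, the five phenols, and the benzylic C2–O1 and C2′–O1′ bonds, which ionise under boron halides or strong acid (para-oxygen donors on rings B and E) and can be hydrogenolysed. The phenols are therefore carried as benzyl ethers that leave under neutral conditions, the C4′ oxygen as a methoxymethyl ether, and the formyl carbon as a nitrile. The key step exploits the fact that O1′, C7a′, C3a′, C3′ and ring F make up the phenol-ester half of a 4-aryl-3,4-dihydrocoumarin whose lactone carbonyl ends as a carboxyl on C2′, the handle for ring E; because both carbons ortho to C3a′ carry oxygen, a 5,7-dioxygenated coumarin also supplies the C4′ oxygen needed for the later C–C bond. Rings B and E are the same aryl group and both halves share one substitution pattern, so a single four-operation module (conjugate arylation, bromination, ring contraction, decarboxylative arylation) is used twice.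

## Logic of the disconnections

27 ⇒ 26. No skeletal bond is cut; the C5 formyl group is traced to a cyano group. A cyano group tolerates amide bases, hydroxide, organozinc reagents and hydrogen, which a formyl group does not, so the last bond-forming steps need no carbonyl protection. The forward step must be a hydride reduction that stops at the imine stage in the presence of five phenols.

26 ⇒ 25. The five O–CH2Ph bonds are cut. Benzyl is chosen because it leaves under neutral hydrogenolysis, whereas ethers that need boron halides would ionise C2–O1 and C2′–O1′. The forward step must cleave aryl benzyl ethers faster than the cyclic benzylic ethers and the nitrile.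

25 ⇒ 23 + 11. The C2–ring B bond is cut, leaving a carboxyl on C2. A radical at C2 is arylated trans to the C3 substituent whatever the configuration of the acid, and ring B comes from the same arylmetal as ring E. The forward coupling must outrun β-hydride loss to the aromatic benzofuran.

23 ⇒ 22. The C2–O1 bond is cut and the carboxyl carbon is rejoined to O1, expanding ring G to a bromolactone. This is the second use of the key contraction; it needs a phenoxide para to a cyano group to close a five-membered ring by substitution.

22 ⇒ 21. The C–Br bond is cut. The forward step is enolate bromination anti to the large C4 substituent at low temperature, before the aryl ester enolate can fragment.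

21 ⇒ 18 + 19. The C3–C3a bond and the lactone O–C(=O) bond are cut. C3 is the centre whose configuration relative to the other half must be imposed by a catalyst, and conjugate arylation of an enoate does this; ring A becomes a purchased arene that already carries O1 and the cyano group. The chiral catalyst must override any bias from C3′ and accept two ortho-substituted aryl partners.

18 ⇒ 16 + 17. The C4′–vinyl bond is cut. The enoate carbons that become C3, C2 and the transient carboxyl are brought in as one three-carbon unit in a single coupling, which must work on a hindered aryl sulfonate.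

16 ⇒ 15 ⇒ 13. The O–S bond and then the O–CH2OMe bond are cut. The C4′ oxygen has to stay masked until the low-valent nickel chemistry at C2′ is over, because an aryl sulfonate would not survive it. The forward deprotection must spare benzyl ethers and the C2′–O1′ bond.

13 ⇒ 8 + 11. The C2′–ring E bond is cut, leaving a carboxyl on C2′. The reasoning and the demand are the same as for 25 ⇒ 23 + 11.

11 ⇒ 9. The carbon–zinc bond is cut back to the carbon–bromine bond. One stock of the arylmetal then serves both arylations, and the forward metalation must leave the benzyl ether alone.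

8 ⇒ 7. The C2′–O1′ bond is cut and the carboxyl carbon is rejoined to O1′, giving the trans bromolactone. This converts a furan stereocentre problem into the chemistry of a 4-aryl-dihydrocoumarin, whose only hard centre is set by conjugate addition. The forward step needs lactone opening followed by O-alkylation faster than loss of HBr.

7 ⇒ 6. The C–Br bond is cut. Bromination of the lactone enolate is expected anti to the C4 aryl group.

6 ⇒ 4 + 5. The C3′–ring F bond is cut. This reduces the first half to a flat coumarin and an arylboronic acid. The forward step is an enantioselective 1,4-addition to a coumarin with an alkoxy group peri to the reacting carbon.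

4 ⇒ 3 ⇒ 1 + 2. The two ether O–C bonds are cut. The oxygen para to C4a (future O6′) must be distinguished from the peri oxygen (future C4′–O), so the forward benzylation must be regioselective.

## Other disconnections considered

Alternative 1: The cut is C3a–C4 and C7a–C7, so benzene ring A is built last in its half. The lactone A1 is O-silylated to the ketene acetal A2, which undergoes an inverse-demand cycloaddition with methyl coumalate A3. Loss of CO2 and silanol then gives the benzofuran ester A4.
- In its favour: the polarity of the two partners puts the ester carbon para to O1 without any directing group, the C2/C3 centres of A1 are carried through untouched, and no transition metal is needed. The ester is a robust precursor of the aldehyde. On these points it is the equal of the chosen plan, and it is the better in avoiding a nitrile reduction next to free phenols.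
- Against it here: A4 carries ring C only as a 3,5-dimethoxyphenyl group. Ring D would still have to be grown on an unactivated C–H ortho to C4′, with C2′/C3′ set relative to C2/C3, so the hardest stereochemical relation is postponed, not solved. A1 needs its own enantioselective synthesis, A2 is a hindered dienophile, and the methyl ethers of A4 would need boron halides at the end.
- Comparison: structurally it builds a benzene ring that the chosen plan simply buys as 19. Mechanistically a thermal pericyclic cascade is as stereochemically innocent as the substitution of step 5. In step count it is longer once ring D is added.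

Alternative 2: The cut is C2–O1 with a C3–H bond formed in the same event. A chiral Brønsted acid of the imidodiphosphorimidate class would protonate C3 of the triarylethylene A5, and the ring A phenol would capture the benzylic cation at C2 to give A6.
- In its favour: ring G and both of its stereocentres arise in one late, convergent, catalytic step. The alkene geometry of A5 is of no concern, and the bromine of A6 is a direct handle for the formyl group. On step economy it is the better: one operation against five for the second module (steps 10–14). Its trans preference is the equal of the chosen plan.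
- Against it here: the enantiodetermining protonation would occur at a carbon flanked by two ortho-substituted aryl groups inside a large, already chiral substrate, which goes beyond the substrates this catalysis is known for. The cation at C2 lies next to the electron-rich rings C and F (Friedel–Crafts capture), the same acid can ionise C2′–O1′ of ring D, and the phenol para to bromine is a weak nucleophile. The methyl ethers would need boron halides, which these rings do not tolerate.
- Comparison: both plans close a furan ring by forming the benzylic C–O bond. The chosen plan does so under base by substitution, with no carbocation next to electron-rich arenes, and sets C3 by a conjugate addition of established scope. Alternative 2 is shorter but rests on one untested event.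

Alternative 3: The cut is C2′–C3′ and C2′–O1′ of ring D. Base would release the ortho-quinone methide A8 from the sulfone A7. The benzylic ylide of the C2-symmetric sulfonium salt A9 would add to the exocyclic carbon (C3′) and the phenoxide would displace the sulfide at C2′, giving A10.
- In its favour: two bonds, the ring and both stereocentres are formed in one step with all three aryl groups in place. A10 already carries bromine at C4′, so the deprotection and sulfonylation of steps 8 and 9 would be unnecessary; here it is the better on step economy. Its trans outcome (anti betaine, then closure with inversion) is the equal of the chosen plan.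
- Against it here: the absolute configuration depends on the facial selectivity of a semi-stabilised ylide towards a transient acceptor of undefined geometry, twisted by the ortho bromine. C3′ is fixed only indirectly through C2′ and the betaine selectivity. Such thiolanium ylides are established for additions to carbonyl groups, not for this acceptor class. A7 must be assembled on a phenol with two different ortho positions, A8 can dimerise, and the methyl ethers of A10 again need boron halides.
- Comparison: the same ring is made from different bonds. The chosen plan sets C3′ first by a catalyst and C2′ afterwards by an independent event, so a shortfall at one centre does not compromise the other, and its protecting groups are chosen for neutral removal. Alternative 3 is shorter but less certain in absolute control.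

Key step: step 5

Remark on the chemistry: the (R)-bisphosphine arylrhodium species is assumed to attack the same enoate face (re at the α-carbon) of the cyclic Z-enoate 4 and of the acyclic E-enoate 18; if a model reaction showed the opposite sense for 18, (S)-BINAP would be used in step 11 with nothing else changed. Compound 19 is taken to be a catalogue boronic acid.

## Route

Step 1
Reactants: 1 5,7-dihydroxycoumarin; 2 benzyl bromide
Product: 3 7-(benzyloxy)-5-hydroxy-2H-chromen-2-one
Conditions: 2 (1.0 equiv), K2CO3 (1.0 equiv), DMF, rt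
Reagents that add atoms: none
Why: Williamson etherification; the 7-hydroxyl is the more acidic and less hindered phenol (para to C4a, no peri hydrogen), so one equivalent of base and halide should alkylate it preferentially.

Step 2
Reactants: 3 7-(benzyloxy)-5-hydroxy-2H-chromen-2-one
Product: 4 7-(benzyloxy)-5-(methoxymethoxy)-2H-chromen-2-one
Conditions: MOMCl, K2CO3, acetone, 0 °C → rt
Reagents that add atoms: chloromethyl methyl ether COCCl
Why: O-alkylation of the remaining phenol as an acetal ether that is stable to base, hydroxide and organozinc reagents and is later removable without touching benzyl ethers.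

Step 3
Reactants: 4 7-(benzyloxy)-5-(methoxymethoxy)-2H-chromen-2-one; 5 [3,5-bis(benzyloxy)phenyl]boronic acid
Product: 6 (4R)-7-(benzyloxy)-4-[3,5-bis(benzyloxy)phenyl]-5-(methoxymethoxy)-3,4-dihydro-2H-chromen-2-one
Conditions: Rh(acac)(C2H4)2 (3 mol %), (R)-SEGPHOS, 5 (3 equiv), dioxane/H2O 10:1, 60 °C
Reagents that add atoms: none
Why: Rhodium-catalysed asymmetric 1,4-addition of an arylboronic acid to a coumarin; the arylrhodium species bound to the (R)-bisphosphine inserts the C3=C4 bond from the face that gives 4R (catalyst control, sets the future C3′) and water releases the product; an ethylene-ligated rhodium source is chosen over a cyclooctadiene one so that no diene-bound rhodium remains as an achiral background catalyst.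

Step 4
Reactants: 6 (4R)-4-aryl-dihydrocoumarin of step 3
Product: 7 (3S,4R)-7-(benzyloxy)-4-[3,5-bis(benzyloxy)phenyl]-3-bromo-5-(methoxymethoxy)-3,4-dihydro-2H-chromen-2-one (trans)
Conditions: LiN(SiMe3)2, THF, −78 °C; NBS, −78 °C; aq NH4Cl
Reagents that add atoms: N-bromosuccinimide O=C1CCC(=O)N1Br
Why: Electrophilic bromination of a lactone lithium enolate; the C4 aryl group, held pseudoaxial by the peri 5-alkoxy group, shields one face, so bromine should enter anti to it and give the trans (3S,4R) bromide.

Step 5
Reactants: 7 (3S,4R)-3-bromo-4-aryl-dihydrocoumarin of step 4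
Product: 8 (2R,3R)-6-(benzyloxy)-3-[3,5-bis(benzyloxy)phenyl]-4-(methoxymethoxy)-2,3-dihydro-1-benzofuran-2-carboxylic acid (trans)
Conditions: NaOH (1 M aq, 3 equiv), THF, 0 °C → rt; then cold 1 M HCl to pH 3
Reagents that add atoms: sodium hydroxide [Na+].[OH-]
Why: Hydroxide adds to the aryl ester carbonyl and opens the lactone to a carboxylate and the phenoxide on C7a′. After rotation about the former C3–C4 bond this phenoxide attacks the α-carbon from the side opposite to bromide in an intramolecular SN2 reaction, forming C2′–O1′ and contracting the six-membered lactone to furan ring D by a 5-exo-tet closure. The closest known reaction type is the Perkin contraction of 3-halocoumarins to benzofuran-2-carboxylic acids, in its saturated form (3-halo-3,4-dihydrocoumarin to 2,3-dihydrobenzofuran-2-carboxylic acid with alkali). The new stereocentre C2′ is controlled by stereospecific inversion at the brominated carbon, whose configuration was set anti to the aryl group in step 4, so the trans bromide should give the trans (2R,3R) acid, while C3′ is not acidic under these conditions and is untouched. The step needs O-alkylation to outrun loss of HBr, attack of external hydroxide at the α-carbon and enolisation of the bromolactone; this is secured by the high effective molarity of a phenoxide five atoms from the electrophilic carbon, by the low temperature, and by the fact that in the intact trans lactone H-4 and bromine cannot become antiperiplanar. Only one phenoxide is available because the other oxygen ortho to C3a′ is blocked as its methoxymethyl ether, and since ring C is symmetric about the C3a′–C6′ axis even loss of that group would lead to the same skeleton. The carboxylate formed is inert to hydroxide and is liberated by cold dilute acid, which benzyl and methoxymethyl ethers survive.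

Step 6
Reactants: 9 1-(benzyloxy)-4-bromobenzene
Product: 11 [4-(benzyloxy)phenyl]zinc chloride, via arylmagnesium bromide 10 (not isolated)
Conditions: Mg turnings (1.2 equiv), LiCl (1.2 equiv), THF, rt; then ZnCl2 (1.0 equiv, THF), 0 °C → rt; solution titrated with I2 and kept under argon
Reagents that add atoms: zinc chloride Cl[Zn]Cl
Why: Grignard formation by LiCl-assisted insertion of magnesium into the aryl bromide, followed by transmetallation to zinc; the aryl benzyl ether is inert to both organometallics, and the titrated arylzinc chloride solution is the stock that supplies steps 7 and 14.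

Step 7
Reactants: 8 dihydrobenzofuran-2-carboxylic acid of step 5; 11 [4-(benzyloxy)phenyl]zinc chloride
Product: 13 (2R,3R)-6-(benzyloxy)-2-[4-(benzyloxy)phenyl]-3-[3,5-bis(benzyloxy)phenyl]-4-(methoxymethoxy)-2,3-dihydro-1-benzofuran, via N-acyloxyphthalimide 12 (not isolated)
Conditions: N-hydroxyphthalimide (1.0 equiv), i-PrN=C=N-i-Pr (1.0 equiv), DMAP (cat.), CH2Cl2, rt; filter, concentrate; then NiCl2·glyme (20 mol %), 4,4′-di-tert-butyl-2,2′-bipyridine (40 mol %), 11 (3 equiv), THF/DMF, rt
Reagents that add atoms: none
Why: Nickel-catalysed decarboxylative Negishi arylation of a redox-active ester; electron transfer from low-valent nickel to 12 releases CO2 and phthalimide and leaves the α-oxy radical at C2′, which is captured by the arylnickel species on the face anti to ring F, so reductive elimination should give the trans (2R,3R) product whatever the configuration of the acid.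

Step 8
Reactants: 13 methoxymethyl ether of step 7
Product: 15 (2R,3R)-6-(benzyloxy)-2-[4-(benzyloxy)phenyl]-3-[3,5-bis(benzyloxy)phenyl]-2,3-dihydro-1-benzofuran-4-ol, via aryl trimethylsilyl ether 14 (not isolated)
Conditions: Me3SiOTf, 2,2′-bipyridyl, CH3CN, 0 °C → rt; then H2O, NaHCO3
Reagents that add atoms: none
Why: Cleavage of an aromatic methoxymethyl ether by silyl triflate buffered with 2,2′-bipyridyl, which gives the aryl silyl ether 14 that water hydrolyses on work-up; the medium is nearly neutral, so benzyl ethers and the acid-labile C2′–O1′ bond should be left alone.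

Step 9
Reactants: 15 phenol of step 8
Product: 16 (2R,3R)-6-(benzyloxy)-2-[4-(benzyloxy)phenyl]-3-[3,5-bis(benzyloxy)phenyl]-2,3-dihydro-1-benzofuran-4-yl trifluoromethanesulfonate
Conditions: Tf2O, pyridine, CH2Cl2, 0 °C
Reagents that add atoms: trifluoromethanesulfonic anhydride O=S(=O)(OS(=O)(=O)C(F)(F)F)C(F)(F)F
Why: O-Sulfonylation of a phenol; it turns the C4′ oxygen into a leaving group for palladium chemistry only after the nickel step is over.

Step 10
Reactants: 16 aryl triflate of step 9; 17 methyl acrylate
Product: 18 methyl (2E)-3-{(2R,3R)-6-(benzyloxy)-2-[4-(benzyloxy)phenyl]-3-[3,5-bis(benzyloxy)phenyl]-2,3-dihydro-1-benzofuran-4-yl}prop-2-enoate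
Conditions: Pd(OAc)2 (5 mol %), 1,3-bis(diphenylphosphino)propane, Et3N, DMF, 90 °C
Reagents that add atoms: none
Why: Heck reaction of an aryl triflate with an acrylate (cationic pathway with a chelating diphosphine on zerovalent palladium); syn insertion and syn β-hydride elimination give the E-enoate and no stereocentre is involved.

Step 11
Reactants: 18 E-enoate of step 10; 19 (5-cyano-2-hydroxyphenyl)boronic acid
Product: 21 (4R)-4-{(2R,3R)-6-(benzyloxy)-2-[4-(benzyloxy)phenyl]-3-[3,5-bis(benzyloxy)phenyl]-2,3-dihydro-1-benzofuran-4-yl}-2-oxo-3,4-dihydro-2H-chromene-6-carbonitrile, via diarylpropanoate 20 (not isolated)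
Conditions: Rh(acac)(C2H4)2 (5 mol %), (R)-BINAP, 19 (4 equiv), dioxane/H2O 10:1, 100 °C; then TsOH·H2O (5 mol %), toluene, 80 °C
Reagents that add atoms: none
Why: Rhodium-catalysed asymmetric 1,4-addition of an arylboronic acid to a β-aryl acrylate (3,3-diarylpropanoate synthesis); the (R)-BINAP arylrhodium species should add to the α-re face of the E-enoate and set C3 as R by catalyst control, and acid-catalysed transesterification of 20 then closes the dihydrocoumarin, which also masks the ring A phenol for step 12.

Step 12
Reactants: 21 dihydrocoumarin of step 11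
Product: 22 (3S,4R)-4-{(2R,3R)-6-(benzyloxy)-2-[4-(benzyloxy)phenyl]-3-[3,5-bis(benzyloxy)phenyl]-2,3-dihydro-1-benzofuran-4-yl}-3-bromo-2-oxo-3,4-dihydro-2H-chromene-6-carbonitrile (trans)
Conditions: LiN(SiMe3)2, THF, −78 °C; NBS, −78 °C; aq NH4Cl
Reagents that add atoms: N-bromosuccinimide O=C1CCC(=O)N1Br
Why: Enolate bromination as in step 4; the large C4 substituent directs bromine to the opposite face, and the low temperature keeps the amide base away from the nitrile and the aryl ester enolate from fragmenting.

Step 13
Reactants: 22 bromolactone of step 12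
Product: 23 (2R,3R)-3-{(2R,3R)-6-(benzyloxy)-2-[4-(benzyloxy)phenyl]-3-[3,5-bis(benzyloxy)phenyl]-2,3-dihydro-1-benzofuran-4-yl}-5-cyano-2,3-dihydro-1-benzofuran-2-carboxylic acid
Conditions: NaOH (1 M aq, 3 equiv), THF, 0 °C → rt; then cold 1 M HCl to pH 3
Reagents that add atoms: sodium hydroxide [Na+].[OH-]
Why: Second use of the lactone-opening and 5-exo-tet O-alkylation of step 5, now closing furan ring G; the phenoxide para to the cyano group is less nucleophilic but still intramolecular, the nitrile is inert to cold hydroxide, and the C2 configuration (inversion of the bromide) is in any case reset in step 14.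

Step 14
Reactants: 23 carboxylic acid of step 13; 11 [4-(benzyloxy)phenyl]zinc chloride
Product: 25 (2R,3R)-3-{(2R,3R)-6-(benzyloxy)-2-[4-(benzyloxy)phenyl]-3-[3,5-bis(benzyloxy)phenyl]-2,3-dihydro-1-benzofuran-4-yl}-2-[4-(benzyloxy)phenyl]-2,3-dihydro-1-benzofuran-5-carbonitrile, via N-acyloxyphthalimide 24 (not isolated)
Conditions: N-hydroxyphthalimide (1.0 equiv), i-PrN=C=N-i-Pr (1.0 equiv), DMAP (cat.), CH2Cl2, rt; filter, concentrate; then NiCl2·glyme (20 mol %), 4,4′-di-tert-butyl-2,2′-bipyridine (40 mol %), 11 (3 equiv, stock solution of step 6), THF/DMF, rt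
Reagents that add atoms: none
Why: Decarboxylative Negishi arylation as in step 7; the C2 radical is arylated anti to the very large C3 substituent, which should give the trans (2R,3R) ring G, and aryl nitriles are tolerated by arylzinc reagents at room temperature.

Step 15
Reactants: 25 pentabenzyl ether nitrile of step 14
Product: 26 (2R,3R)-3-[(2R,3R)-3-(3,5-dihydroxyphenyl)-6-hydroxy-2-(4-hydroxyphenyl)-2,3-dihydro-1-benzofuran-4-yl]-2-(4-hydroxyphenyl)-2,3-dihydro-1-benzofuran-5-carbonitrile
Conditions: H2 (1 atm), Pd/C (10 %), THF/EtOAc, rt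
Reagents that add atoms: none
Why: Hydrogenolysis of five aryl benzyl ethers under neutral aprotic conditions, where primary benzyl–oxygen bonds are cleaved much faster than the hindered cyclic benzylic ethers or the nitrile; no acid is involved, so the furan rings are not ionised.

Step 16
Reactants: 26 pentaphenol nitrile of step 15
Product: 27 (2R,3R)-3-[(2R,3R)-3-(3,5-dihydroxyphenyl)-6-hydroxy-2-(4-hydroxyphenyl)-2,3-dihydro-1-benzofuran-4-yl]-2-(4-hydroxyphenyl)-2,3-dihydro-1-benzofuran-5-carbaldehyde (target)
Conditions: i-Bu2AlH (8 equiv), THF, −78 → 0 °C; then 1 M HCl (aq), 0 °C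
Reagents that add atoms: water O
Why: Reduction of an aryl nitrile by a dialkylaluminium hydride to the N-aluminio imine, hydrolysed to the aldehyde on work-up; the phenols are first converted to aluminium phenoxides (hence the excess), and the imine stage resists further hydride so that the aldehyde level is reached only after quenching.

## Compound list

1 | 5,7-dihydroxycoumarin | O=c1ccc2c(O)cc(O)cc2o1 | starting material
2 | benzyl bromide | BrCc1ccccc1 | starting material
3 | 7-(benzyloxy)-5-hydroxy-2H-chromen-2-one | O=c1ccc2c(O)cc(OCc3ccccc3)cc2o1 | intermediate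
4 | 7-(benzyloxy)-5-(methoxymethoxy)-2H-chromen-2-one | O=c1ccc2c(OCOC)cc(OCc3ccccc3)cc2o1 | intermediate
5 | [3,5-bis(benzyloxy)phenyl]boronic acid | OB(O)c1cc(OCc2ccccc2)cc(OCc2ccccc2)c1 | starting material
6 | (4R)-7-(benzyloxy)-4-[3,5-bis(benzyloxy)phenyl]-5-(methoxymethoxy)-3,4-dihydro-2H-chromen-2-one | COCOc1cc(OCc3ccccc3)cc2c1[C@@H](c1cc(OCc3ccccc3)cc(OCc3ccccc3)c1)CC(=O)O2 | intermediate
7 | (3S,4R)-7-(benzyloxy)-4-[3,5-bis(benzyloxy)phenyl]-3-bromo-5-(methoxymethoxy)-3,4-dihydro-2H-chromen-2-one | COCOc1cc(OCc3ccccc3)cc2c1[C@@H](c1cc(OCc3ccccc3)cc(OCc3ccccc3)c1)[C@H](Br)C(=O)O2 | intermediate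
8 | (2R,3R)-6-(benzyloxy)-3-[3,5-bis(benzyloxy)phenyl]-4-(methoxymethoxy)-2,3-dihydro-1-benzofuran-2-carboxylic acid | COCOc1cc(OCc3ccccc3)cc2c1[C@@H](c1cc(OCc3ccccc3)cc(OCc3ccccc3)c1)[C@H](C(=O)O)O2 | intermediate
9 | 1-(benzyloxy)-4-bromobenzene | Brc1ccc(OCc2ccccc2)cc1 | starting material
10 | [4-(benzyloxy)phenyl]magnesium bromide | Br[Mg]c1ccc(OCc2ccccc2)cc1 | intermediate (not isolated)
11 | [4-(benzyloxy)phenyl]zinc chloride | Cl[Zn]c1ccc(OCc2ccccc2)cc1 | intermediate
12 | 1,3-dioxoisoindolin-2-yl (2R,3R)-6-(benzyloxy)-3-[3,5-bis(benzyloxy)phenyl]-4-(methoxymethoxy)-2,3-dihydro-1-benzofuran-2-carboxylate | COCOc1cc(OCc3ccccc3)cc2c1[C@@H](c1cc(OCc3ccccc3)cc(OCc3ccccc3)c1)[C@H](C(=O)ON1C(=O)c3ccccc3C1=O)O2 | intermediate (not isolated)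
13 | (2R,3R)-6-(benzyloxy)-2-[4-(benzyloxy)phenyl]-3-[3,5-bis(benzyloxy)phenyl]-4-(methoxymethoxy)-2,3-dihydro-1-benzofuran | COCOc1cc(OCc3ccccc3)cc2c1[C@@H](c1cc(OCc3ccccc3)cc(OCc3ccccc3)c1)[C@H](c1ccc(OCc3ccccc3)cc1)O2 | intermediate
14 | {[(2R,3R)-6-(benzyloxy)-2-[4-(benzyloxy)phenyl]-3-[3,5-bis(benzyloxy)phenyl]-2,3-dihydro-1-benzofuran-4-yl]oxy}trimethylsilane | C[Si](C)(C)Oc1cc(OCc3ccccc3)cc2c1[C@@H](c1cc(OCc3ccccc3)cc(OCc3ccccc3)c1)[C@H](c1ccc(OCc3ccccc3)cc1)O2 | intermediate (not isolated)
15 | (2R,3R)-6-(benzyloxy)-2-[4-(benzyloxy)phenyl]-3-[3,5-bis(benzyloxy)phenyl]-2,3-dihydro-1-benzofuran-4-ol | Oc1cc(OCc3ccccc3)cc2c1[C@@H](c1cc(OCc3ccccc3)cc(OCc3ccccc3)c1)[C@H](c1ccc(OCc3ccccc3)cc1)O2 | intermediate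
16 | (2R,3R)-6-(benzyloxy)-2-[4-(benzyloxy)phenyl]-3-[3,5-bis(benzyloxy)phenyl]-2,3-dihydro-1-benzofuran-4-yl trifluoromethanesulfonate | O=S(=O)(Oc1cc(OCc3ccccc3)cc2c1[C@@H](c1cc(OCc3ccccc3)cc(OCc3ccccc3)c1)[C@H](c1ccc(OCc3ccccc3)cc1)O2)C(F)(F)F | intermediate
17 | methyl acrylate | C=CC(=O)OC | starting material
18 | methyl (2E)-3-{(2R,3R)-6-(benzyloxy)-2-[4-(benzyloxy)phenyl]-3-[3,5-bis(benzyloxy)phenyl]-2,3-dihydro-1-benzofuran-4-yl}prop-2-enoate | COC(=O)/C=C/c1cc(OCc3ccccc3)cc2c1[C@@H](c1cc(OCc3ccccc3)cc(OCc3ccccc3)c1)[C@H](c1ccc(OCc3ccccc3)cc1)O2 | intermediate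
19 | (5-cyano-2-hydroxyphenyl)boronic acid | N#Cc1ccc(O)c(B(O)O)c1 | starting material
20 | methyl (3R)-3-{(2R,3R)-6-(benzyloxy)-2-[4-(benzyloxy)phenyl]-3-[3,5-bis(benzyloxy)phenyl]-2,3-dihydro-1-benzofuran-4-yl}-3-(5-cyano-2-hydroxyphenyl)propanoate | COC(=O)C[C@@H](c1cc(C#N)ccc1O)c1cc(OCc3ccccc3)cc2c1[C@@H](c1cc(OCc3ccccc3)cc(OCc3ccccc3)c1)[C@H](c1ccc(OCc3ccccc3)cc1)O2 | intermediate (not isolated)
21 | (4R)-4-{(2R,3R)-6-(benzyloxy)-2-[4-(benzyloxy)phenyl]-3-[3,5-bis(benzyloxy)phenyl]-2,3-dihydro-1-benzofuran-4-yl}-2-oxo-3,4-dihydro-2H-chromene-6-carbonitrile | N#Cc1ccc2c(c1)[C@@H](c1cc(OCc4ccccc4)cc3c1[C@@H](c1cc(OCc4ccccc4)cc(OCc4ccccc4)c1)[C@H](c1ccc(OCc4ccccc4)cc1)O3)CC(=O)O2 | intermediate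
22 | (3S,4R)-4-{(2R,3R)-6-(benzyloxy)-2-[4-(benzyloxy)phenyl]-3-[3,5-bis(benzyloxy)phenyl]-2,3-dihydro-1-benzofuran-4-yl}-3-bromo-2-oxo-3,4-dihydro-2H-chromene-6-carbonitrile | N#Cc1ccc2c(c1)[C@@H](c1cc(OCc4ccccc4)cc3c1[C@@H](c1cc(OCc4ccccc4)cc(OCc4ccccc4)c1)[C@H](c1ccc(OCc4ccccc4)cc1)O3)[C@H](Br)C(=O)O2 | intermediate
23 | (2R,3R)-3-{(2R,3R)-6-(benzyloxy)-2-[4-(benzyloxy)phenyl]-3-[3,5-bis(benzyloxy)phenyl]-2,3-dihydro-1-benzofuran-4-yl}-5-cyano-2,3-dihydro-1-benzofuran-2-carboxylic acid | N#Cc1ccc2c(c1)[C@@H](c1cc(OCc4ccccc4)cc3c1[C@@H](c1cc(OCc4ccccc4)cc(OCc4ccccc4)c1)[C@H](c1ccc(OCc4ccccc4)cc1)O3)[C@H](C(=O)O)O2 | intermediate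
24 | 1,3-dioxoisoindolin-2-yl (2R,3R)-3-{(2R,3R)-6-(benzyloxy)-2-[4-(benzyloxy)phenyl]-3-[3,5-bis(benzyloxy)phenyl]-2,3-dihydro-1-benzofuran-4-yl}-5-cyano-2,3-dihydro-1-benzofuran-2-carboxylate | N#Cc1ccc2c(c1)[C@@H](c1cc(OCc4ccccc4)cc3c1[C@@H](c1cc(OCc4ccccc4)cc(OCc4ccccc4)c1)[C@H](c1ccc(OCc4ccccc4)cc1)O3)[C@H](C(=O)ON1C(=O)c3ccccc3C1=O)O2 | intermediate (not isolated)
25 | (2R,3R)-3-{(2R,3R)-6-(benzyloxy)-2-[4-(benzyloxy)phenyl]-3-[3,5-bis(benzyloxy)phenyl]-2,3-dihydro-1-benzofuran-4-yl}-2-[4-(benzyloxy)phenyl]-2,3-dihydro-1-benzofuran-5-carbonitrile | N#Cc1ccc2c(c1)[C@@H](c1cc(OCc4ccccc4)cc3c1[C@@H](c1cc(OCc4ccccc4)cc(OCc4ccccc4)c1)[C@H](c1ccc(OCc4ccccc4)cc1)O3)[C@H](c1ccc(OCc4ccccc4)cc1)O2 | intermediate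
26 | (2R,3R)-3-[(2R,3R)-3-(3,5-dihydroxyphenyl)-6-hydroxy-2-(4-hydroxyphenyl)-2,3-dihydro-1-benzofuran-4-yl]-2-(4-hydroxyphenyl)-2,3-dihydro-1-benzofuran-5-carbonitrile | N#Cc1ccc2c(c1)[C@@H](c1cc(O)cc3c1[C@@H](c1cc(O)cc(O)c1)[C@H](c1ccc(O)cc1)O3)[C@H](c1ccc(O)cc1)O2 | intermediate
27 | (2R,3R)-3-[(2R,3R)-3-(3,5-dihydroxyphenyl)-6-hydroxy-2-(4-hydroxyphenyl)-2,3-dihydro-1-benzofuran-4-yl]-2-(4-hydroxyphenyl)-2,3-dihydro-1-benzofuran-5-carbaldehyde | O=Cc1ccc2c(c1)[C@@H](c1cc(O)cc3c1[C@@H](c1cc(O)cc(O)c1)[C@H](c1ccc(O)cc1)O3)[C@H](c1ccc(O)cc1)O2 | target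

## Step count and least certain steps

Total step count: 16. Longest linear sequence: 15 steps (steps 1 to 5 and 7 to 16, from 1 to 27); step 6 is a one-step side branch that turns 9 into the stock of 11 used in steps 7 and 14. Compounds 2, 5, 9, 17 and 19 enter as purchased building blocks.

Step 5 (key step). The ring-opened bromo carboxylate may lose HBr once rotation makes H and Br antiperiplanar, external hydroxide may substitute at the α-carbon, or carboxylate participation may erode the inversion. Fallback from 6, returning at 8: the lithium enolate of 6 is oxidised with 2-(phenylsulfonyl)-3-phenyloxaziridine anti to the aryl group to the trans 3-hydroxy lactone F1. K2CO3 in methanol opens it to the methyl 2-hydroxy-3,3-diarylpropanoate F2 with one free phenol. A Mitsunobu reaction (PPh3, diisopropyl azodicarboxylate) then forms the same C2′–O1′ bond with inversion, without halide or hydroxide, to give the methyl ester F3, and LiOH gives 8.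

Step 11. Insertion may be slow because both aryl groups at the new methine are ortho-substituted, protodeboronation of the ortho-hydroxy boronic acid may outrun addition, the C3′ centre may oppose the catalyst (mismatched facial selectivity), lactonisation may stop short, and the acid used for ring closure may ionise C2′–O1′. Fallback from 16, returning at 21: Miyaura borylation (Pd(dppf)Cl2, bis(pinacolato)diboron, KOAc, dioxane) gives the pinacol boronate F4. F4 is then added under Rh(acac)(C2H4)2/(R)-SEGPHOS in aqueous dioxane to an excess of purchased 2-oxo-2H-chromene-6-carbonitrile, reversing the roles of the partners and giving the lactone 21 directly, with no acid treatment.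

Step 3. Turnover may be poor because the 5-alkoxy group is peri to the reacting carbon and the coumarin is electron-rich, so hydrolysis of the boronic acid may dominate. Fallback from 4 and 5, returning at 6: oxidative Heck coupling (Pd(OAc)2, 1,10-phenanthroline, O2, DMF) gives the 4-arylcoumarin F5. Asymmetric conjugate reduction with CuH (Cu(OAc)2, DTBM-SEGPHOS, (EtO)2MeSiH, t-BuOH, toluene) then sets C4 by hydride delivery, the ligand enantiomer being chosen for 4R.

Step 7 (the same applies to step 14). The C2′–nickel intermediate may undergo β-hydride elimination, driven by aromatisation to the benzofuran; the radical may be reduced; residual N-hydroxyphthalimide may quench the arylzinc reagent. Fallback from 8 and 9, returning at 13 (and likewise from 23 and 9 to 25): direct photoredox/nickel decarboxylative arylation of the caesium carboxylate with the aryl bromide ([Ir(dF(CF3)ppy)2(dtbbpy)]PF6, NiCl2·glyme, 4,4′-di-tert-butyl-2,2′-bipyridine, Cs2CO3, DMF, blue light). This generates the same C2′ radical oxidatively, without an activated ester or organozinc reagent, and makes no compound outside the list (F0).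

Step 16 (with step 15). Aluminium phenoxides of 26 may aggregate and leave the nitrile unreduced, or reduction may run on to the amine; in step 15 the cyclic benzylic C–O bonds may be hydrogenolysed on prolonged exposure. Fallback from 25, returning at 27: the order is reversed. i-Bu2AlH in toluene at −78 °C reduces the fully benzylated nitrile to the pentabenzyl aldehyde F6, and the benzyl ethers are then removed by transfer hydrogenolysis (Pd/C, 1,4-cyclohexadiene, EtOAc), which is slow towards aryl aldehydes.

Step 1. Alkylation may be unselective between the two phenols or run on to the dibenzyl ether. Fallback from 2, returning at 3: purchased 2,4,6-trihydroxybenzaldehyde is benzylated (K2CO3, DMF) at the only hydroxyl not hydrogen-bonded to the formyl group, giving 4-(benzyloxy)-2,6-dihydroxybenzaldehyde F7. Heating with ethyl (triphenylphosphoranylidene)acetate in N,N-diethylaniline gives the cinnamate F8 (not isolated), which lactonises through either of its two equivalent phenols to 3.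

Further compounds
F1 | step 5 | (3S,4R)-7-(benzyloxy)-4-[3,5-bis(benzyloxy)phenyl]-3-hydroxy-5-(methoxymethoxy)-3,4-dihydro-2H-chromen-2-one | COCOc1cc(OCc3ccccc3)cc2c1[C@@H](c1cc(OCc3ccccc3)cc(OCc3ccccc3)c1)[C@H](O)C(=O)O2
F2 | step 5 | methyl (2S,3R)-3-[4-(benzyloxy)-2-hydroxy-6-(methoxymethoxy)phenyl]-3-[3,5-bis(benzyloxy)phenyl]-2-hydroxypropanoate | COCOc1cc(OCc3ccccc3)cc(O)c1[C@@H](c1cc(OCc3ccccc3)cc(OCc3ccccc3)c1)[C@H](O)C(=O)OC
F3 | step 5 | methyl (2R,3R)-6-(benzyloxy)-3-[3,5-bis(benzyloxy)phenyl]-4-(methoxymethoxy)-2,3-dihydro-1-benzofuran-2-carboxylate | COCOc1cc(OCc3ccccc3)cc2c1[C@@H](c1cc(OCc3ccccc3)cc(OCc3ccccc3)c1)[C@H](C(=O)OC)O2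
F4 | step 11 | 2-{(2R,3R)-6-(benzyloxy)-2-[4-(benzyloxy)phenyl]-3-[3,5-bis(benzyloxy)phenyl]-2,3-dihydro-1-benzofuran-4-yl}-4,4,5,5-tetramethyl-1,3,2-dioxaborolane | CC1(C)OB(OC1(C)C)c1cc(OCc3ccccc3)cc2c1[C@@H](c1cc(OCc3ccccc3)cc(OCc3ccccc3)c1)[C@H](c1ccc(OCc3ccccc3)cc1)O2
F5 | step 3 | 7-(benzyloxy)-4-[3,5-bis(benzyloxy)phenyl]-5-(methoxymethoxy)-2H-chromen-2-one | O=c1cc(-c2cc(OCc3ccccc3)cc(OCc3ccccc3)c2)c2c(OCOC)cc(OCc3ccccc3)cc2o1
F0 | step 7 | none | none
F6 | step 16 | (2R,3R)-3-{(2R,3R)-6-(benzyloxy)-2-[4-(benzyloxy)phenyl]-3-[3,5-bis(benzyloxy)phenyl]-2,3-dihydro-1-benzofuran-4-yl}-2-[4-(benzyloxy)phenyl]-2,3-dihydro-1-benzofuran-5-carbaldehyde | O=Cc1ccc2c(c1)[C@@H](c1cc(OCc4ccccc4)cc3c1[C@@H](c1cc(OCc4ccccc4)cc(OCc4ccccc4)c1)[C@H](c1ccc(OCc4ccccc4)cc1)O3)[C@H](c1ccc(OCc4ccccc4)cc1)O2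
F7 | step 1 | 4-(benzyloxy)-2,6-dihydroxybenzaldehyde | O=Cc1c(O)cc(OCc2ccccc2)cc1O
F8 | step 1 | ethyl (2E)-3-[4-(benzyloxy)-2,6-dihydroxyphenyl]prop-2-enoate | CCOC(=O)/C=C/c1c(O)cc(OCc2ccccc2)cc1O
A1 | alternative 1 | (4S,5R)-4-(3,5-dimethoxyphenyl)-5-(4-methoxyphenyl)oxolan-2-one (trans) | O=C1C[C@@H](c2cc(OC)cc(OC)c2)[C@H](c2ccc(OC)cc2)O1
A2 | alternative 1 | (2R,3S)-3-(3,5-dimethoxyphenyl)-2-(4-methoxyphenyl)-5-(trimethylsilyloxy)-2,3-dihydrofuran | C[Si](C)(C)OC1=C[C@@H](c2cc(OC)cc(OC)c2)[C@H](c2ccc(OC)cc2)O1
A3 | alternative 1 | methyl coumalate (methyl 2-oxo-2H-pyran-5-carboxylate) | COC(=O)c1ccc(=O)oc1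
A4 | alternative 1 | methyl (2R,3R)-3-(3,5-dimethoxyphenyl)-2-(4-methoxyphenyl)-2,3-dihydro-1-benzofuran-5-carboxylate | COC(=O)c1ccc2c(c1)[C@@H](c1cc(OC)cc(OC)c1)[C@H](c1ccc(OC)cc1)O2
A5 | alternative 2 | 4-bromo-2-{1-[(2R,3R)-3-(3,5-dimethoxyphenyl)-6-methoxy-2-(4-methoxyphenyl)-2,3-dihydro-1-benzofuran-4-yl]-2-(4-methoxyphenyl)ethenyl}phenol (either alkene isomer) | COc1ccc(C=C(c2cc(Br)ccc2O)c2cc(OC)cc3c2[C@@H](c2cc(OC)cc(OC)c2)[C@H](c2ccc(OC)cc2)O3)cc1
A6 | alternative 2 | (2R,3R)-5-bromo-3-[(2R,3R)-3-(3,5-dimethoxyphenyl)-6-methoxy-2-(4-methoxyphenyl)-2,3-dihydro-1-benzofuran-4-yl]-2-(4-methoxyphenyl)-2,3-dihydro-1-benzofuran | Brc1ccc2c(c1)[C@@H](c1cc(OC)cc3c1[C@@H](c1cc(OC)cc(OC)c1)[C@H](c1ccc(OC)cc1)O3)[C@H](c1ccc(OC)cc1)O2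
A7 | alternative 3 | 3-bromo-2-[(3,5-dimethoxyphenyl)(4-methylbenzenesulfonyl)methyl]-5-methoxyphenol (racemic at the benzylic carbon) | COc1cc(O)c(C(c2cc(OC)cc(OC)c2)S(=O)(=O)c2ccc(C)cc2)c(Br)c1
A8 | alternative 3 | 3-bromo-2-[(3,5-dimethoxyphenyl)methylidene]-5-methoxycyclohexa-3,5-dien-1-one (either alkene isomer) | O=C1C=C(OC)C=C(Br)C1=Cc1cc(OC)cc(OC)c1
A9 | alternative 3 | (2R,5R)-1-(4-methoxybenzyl)-2,5-dimethylthiolan-1-ium trifluoromethanesulfonate (one enantiomer shown) | C[C@@H]1CC[C@@H](C)[S+]1Cc1ccc(OC)cc1.[O-]S(=O)(=O)C(F)(F)F
A10 | alternative 3 | (2R,3R)-4-bromo-3-(3,5-dimethoxyphenyl)-6-methoxy-2-(4-methoxyphenyl)-2,3-dihydro-1-benzofuran | Brc1cc(OC)cc2c1[C@@H](c1cc(OC)cc(OC)c1)[C@H](c1ccc(OC)cc1)O2
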